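## Retrosynthetic overview

- The acid comes from its methyl ester, which comes from a Z-selective Still–Gennari olefination of a C7′ aldehyde (side-chain carbons are numbered C1′ outward from chromane C2).
- That aldehyde comes from a chromane-bearing 1,1-dichloroalkene by two successive Negishi couplings. The first installs a propanal homoenolate (β-zincated acetal) trans to the chain; this is the key C4′–C5′ bond and fixes the E alkene. The second installs the methyl group.
- The dichloroalkene comes from a C3′ aldehyde, made by oxidative cleavage of the prenyl terminus of a linalool-derived chromane.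
- The chromane comes from aryl C–O ring closure of a bromo tertiary alcohol, itself made by B-alkyl Suzuki coupling of (R)-linalool (source of C2) with 2-bromo-1-iodo-5-methoxy-3-methylbenzene (from 4-methoxy-2-methylaniline).
- Ring order: the benzene ring is bought; the dihydropyran ring is the only ring formed (step 4).

Assumption: commercial (R)-(−)-linalool of ≥97% ee is used, and the target is read from the SMILES as 2R, 2Z (acid end), 6E.

## Route

Step 1
Reactants: 1 4-methoxy-2-methylaniline
Product: 2 2-iodo-4-methoxy-6-methylaniline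
Conditions: NIS (1.05 equiv), MeCN, 0 °C to rt, dark
Reagents that add atoms: N-iodosuccinimide, O=C1CCC(=O)N1I
Why: Electrophilic aromatic iodination, in which the amino group directs iodine to its only free ortho position (para is blocked by OMe), the future C4a.

Step 2
Reactants: 2 2-iodo-4-methoxy-6-methylaniline
Product: 4 2-bromo-1-iodo-5-methoxy-3-methylbenzene, via arenediazonium bromide 3 (not isolated)
Conditions: NaNO2, 48% aq HBr, MeCN/H2O, 0 °C; then CuBr, 0 to 60 °C
Reagents that add atoms: hydrobromic acid, Br; sodium nitrite, [Na+].[O-]N=O (second nitrogen of intermediate 3 only)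
Why: Sandmeyer bromination replaces the amino group by bromine, giving an arene whose C–I bond (future C4a) is more reactive than its C–Br bond (future C8a).

Step 3
Reactants: 5 (R)-linalool [(3R)-3,7-dimethylocta-1,6-dien-3-ol]; 4 2-bromo-1-iodo-5-methoxy-3-methylbenzene
Product: 7 (3R)-1-(2-bromo-5-methoxy-3-methylphenyl)-3,7-dimethyloct-6-en-3-ol, via B-alkyl-9-BBN adduct 6 (not isolated)
Conditions: 9-BBN dimer (1.1 equiv), THF, 0 °C to rt; then 4, Pd(dppf)Cl2 (5 mol%), 3 M aq NaOH, THF/DMF, rt to 45 °C
Reagents that add atoms: 9-borabicyclo[3.3.1]nonane, B1C2CCCC1CCC2 (boron and its ring carbons are in intermediate 6 only, not in 7)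
Why: Anti-Markovnikov hydroboration of the vinyl group (9-BBN leaves the trisubstituted alkene alone) followed by B-alkyl Suzuki–Miyaura coupling at C–I in preference to C–Br; the carbinol stereocentre of linalool is not touched and becomes C2 of the target.

Step 4
Reactants: 7 (3R)-1-(2-bromo-5-methoxy-3-methylphenyl)-3,7-dimethyloct-6-en-3-ol
Product: 8 (2R)-6-methoxy-2,8-dimethyl-2-(4-methylpent-3-en-1-yl)chromane
Conditions: Pd(OAc)2 (5 mol%), 2-(di-tert-butylphosphino)-1,1'-binaphthyl (6 mol%), Cs2CO3 (1.5 equiv), toluene, 80 °C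
Reagents that add atoms: none
Why: Intramolecular palladium-catalysed aryl C–O coupling (Buchwald-type etherification) closes the dihydropyran ring; the tertiary alkoxide has no β-hydrogen, and the stereocentre is retained because only the aryl–O bond is formed.

Step 5
Reactants: 8 (2R)-6-methoxy-2,8-dimethyl-2-(4-methylpent-3-en-1-yl)chromane
Product: 10 3-[(2S)-6-methoxy-2,8-dimethylchroman-2-yl]propanal, via vicinal diol 9 (not isolated)
Conditions: OsO4 (2 mol%), NaIO4 (4 equiv), 2,6-lutidine (2 equiv), dioxane/H2O 3:1, rt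
Reagents that add atoms: sodium periodate, [Na+].[O-]I(=O)(=O)=O; osmium tetroxide, O=[Os](=O)(=O)=O (catalytic oxygen carrier)
Why: Lemieux–Johnson dihydroxylation and glycol cleavage of the only alkene gives the C3′ aldehyde and acetone (the S descriptor reflects a CIP priority change only).

Step 6
Reactants: 10 3-[(2S)-6-methoxy-2,8-dimethylchroman-2-yl]propanal
Product: 11 (2R)-2-(4,4-dichlorobut-3-en-1-yl)-6-methoxy-2,8-dimethylchromane
Conditions: PPh3 (4 equiv), CCl4 (excess), THF, 60 °C
Reagents that add atoms: carbon tetrachloride, ClC(Cl)(Cl)Cl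
Why: Wittig-type dichloromethylenation by Ph3P=CCl2 generated in the flask converts the aldehyde into the gem-dichloroalkene, whose CCl2 carbon becomes C4′.

Step 7
Reactants: 11 (2R)-2-(4,4-dichlorobut-3-en-1-yl)-6-methoxy-2,8-dimethylchromane; 12 [2-(1,3-dioxolan-2-yl)ethyl]zinc bromide
Product: 13 (2R)-2-[(3Z)-4-chloro-6-(1,3-dioxolan-2-yl)hex-3-en-1-yl]-6-methoxy-2,8-dimethylchromane
Conditions: 12 (1.6 equiv, 0.5 M in THF), Pd(DPEphos)Cl2 (5 mol%), THF/DMF 2:1, 23 to 50 °C
Reagents that add atoms: none
Why: Negishi coupling of a propanal homoenolate equivalent, in which the zinc-bearing carbon of 12 (the normally electrophilic β-carbon of acrolein) is joined to the normally electrophilic dihalovinyl carbon of 11; zerovalent palladium inserts into the less hindered C–Cl bond trans to the chain (the known trans-selective mono-alkylation of 1,1-dichloro-1-alkenes with alkylzinc halides), so the three-carbon unit lands trans to C2′ and the E geometry of the future alkene is fixed.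

Step 8
Reactants: 13 (2R)-2-[(3Z)-4-chloro-6-(1,3-dioxolan-2-yl)hex-3-en-1-yl]-6-methoxy-2,8-dimethylchromane
Product: 15 (4E)-7-[(2R)-6-methoxy-2,8-dimethylchroman-2-yl]-4-methylhept-4-enal, via dioxolane acetal 14 (not isolated)
Conditions: Me2Zn (2 equiv), Pd(P(tBu)3)2 (5 mol%), THF, 23 to 50 °C; then 2 M aq HCl, THF, rt
Reagents that add atoms: dimethylzinc, C[Zn]C; water, O
Why: A second Negishi coupling under a bulky trialkylphosphine palladium catalyst replaces the remaining alkenyl chloride by methyl with retention of geometry, giving the E trisubstituted alkene, and the acidic work-up hydrolyses the dioxolane to the aldehyde.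

Step 9
Reactants: 15 (4E)-7-[(2R)-6-methoxy-2,8-dimethylchroman-2-yl]-4-methylhept-4-enal; 16 methyl 2-[bis(2,2,2-trifluoroethoxy)phosphoryl]propanoate
Product: 17 methyl (2Z,6E)-9-[(2R)-6-methoxy-2,8-dimethylchroman-2-yl]-2,6-dimethylnona-2,6-dienoate
Conditions: 16 (1.3 equiv), KN(SiMe3)2 (1.25 equiv), 18-crown-6 (3 equiv), THF, −78 °C
Reagents that add atoms: none
Why: Still–Gennari olefination, in which the electron-poor trifluoroethyl phosphonate eliminates under kinetic control to give the Z α-methyl enoate (chain cis to the ester).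

Step 10
Reactants: 17 methyl (2Z,6E)-9-[(2R)-6-methoxy-2,8-dimethylchroman-2-yl]-2,6-dimethylnona-2,6-dienoate
Product: 18 (2Z,6E)-9-[(2R)-6-methoxy-2,8-dimethylchroman-2-yl]-2,6-dimethylnona-2,6-dienoic acid
Conditions: LiOH·H2O (5 equiv), THF/MeOH/H2O 3:1:1, rt to 40 °C; then 1 M aq HCl to pH 3
Reagents that add atoms: lithium hydroxide, [Li+].[OH-]
Why: Ester saponification by acyl–oxygen cleavage under mild conditions that do not isomerise either alkene or touch the chromane.

## Compound list

1 | 4-methoxy-2-methylaniline | COc1ccc(N)c(C)c1 | starting material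
2 | 2-iodo-4-methoxy-6-methylaniline | COc1cc(C)c(N)c(I)c1 | intermediate
3 | 2-iodo-4-methoxy-6-methylbenzenediazonium bromide (not isolated) | COc1cc(C)c([N+]#N)c(I)c1.[Br-] | intermediate
4 | 2-bromo-1-iodo-5-methoxy-3-methylbenzene | COc1cc(C)c(Br)c(I)c1 | intermediate
5 | (R)-linalool, (3R)-3,7-dimethylocta-1,6-dien-3-ol | C=C[C@@](C)(CCC=C(C)C)O | starting material
6 | (3S)-1-(9-borabicyclo[3.3.1]nonan-9-yl)-3,7-dimethyloct-6-en-3-ol (not isolated) | B1(CC[C@@](C)(CCC=C(C)C)O)C2CCCC1CCC2 | intermediate
7 | (3R)-1-(2-bromo-5-methoxy-3-methylphenyl)-3,7-dimethyloct-6-en-3-ol | COc1cc(C)c(Br)c(c1)CC[C@@](C)(CCC=C(C)C)O | intermediate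
8 | (2R)-6-methoxy-2,8-dimethyl-2-(4-methylpent-3-en-1-yl)chromane | COc1cc(C)c2c(c1)CC[C@@](C)(CCC=C(C)C)O2 | intermediate
9 | 1-[(2S)-6-methoxy-2,8-dimethylchroman-2-yl]-4-methylpentane-3,4-diol, both C3 epimers (not isolated) | COc1cc(C)c2c(c1)CC[C@@](C)(CCC(O)C(C)(C)O)O2 | intermediate
10 | 3-[(2S)-6-methoxy-2,8-dimethylchroman-2-yl]propanal | COc1cc(C)c2c(c1)CC[C@@](C)(CCC=O)O2 | intermediate
11 | (2R)-2-(4,4-dichlorobut-3-en-1-yl)-6-methoxy-2,8-dimethylchromane | COc1cc(C)c2c(c1)CC[C@@](C)(CCC=C(Cl)Cl)O2 | intermediate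
12 | [2-(1,3-dioxolan-2-yl)ethyl]zinc bromide (commercial 0.5 M THF solution) | Br[Zn]CCC1OCCO1 | starting material
13 | (2R)-2-[(3Z)-4-chloro-6-(1,3-dioxolan-2-yl)hex-3-en-1-yl]-6-methoxy-2,8-dimethylchromane | COc1cc(C)c2c(c1)CC[C@@](C)(CC/C=C(\Cl)CCC1OCCO1)O2 | intermediate
14 | (2R)-2-[(3E)-6-(1,3-dioxolan-2-yl)-4-methylhex-3-en-1-yl]-6-methoxy-2,8-dimethylchromane (not isolated) | COc1cc(C)c2c(c1)CC[C@@](C)(CC/C=C(\C)CCC1OCCO1)O2 | intermediate
15 | (4E)-7-[(2R)-6-methoxy-2,8-dimethylchroman-2-yl]-4-methylhept-4-enal | COc1cc(C)c2c(c1)CC[C@@](C)(CC/C=C(\C)CCC=O)O2 | intermediate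
16 | methyl 2-[bis(2,2,2-trifluoroethoxy)phosphoryl]propanoate | COC(=O)C(C)P(=O)(OCC(F)(F)F)OCC(F)(F)F | starting material
17 | methyl (2Z,6E)-9-[(2R)-6-methoxy-2,8-dimethylchroman-2-yl]-2,6-dimethylnona-2,6-dienoate | COc1cc(C)c2c(c1)CC[C@@](C)(CC/C=C(\C)CC/C=C(/C)C(=O)OC)O2 | intermediate
18 | (2Z,6E)-9-[(2R)-6-methoxy-2,8-dimethylchroman-2-yl]-2,6-dimethylnona-2,6-dienoic acid | COc1cc(C)c2c(c1)CC[C@@](C)(CC/C=C(\C)CC/C=C(/C)C(=O)O)O2 | target

The descriptor at the quaternary carbon reads S in 6, 9 and 10 only because CIP priorities change; the spatial arrangement is that of 5 throughout.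

## Step count and risks

Total steps: 10. Longest linear sequence: 10 steps (1 to 18; the arene enters at step 3, so all steps lie on one line). From linalool it is 8 steps.

The three steps most likely to fail:

**Step 7 (homoenolate coupling).** The risks are over-alkylation at both chlorines, β-hydride reduction of the alkylpalladium intermediate, and slow oxidative addition into the dichloride. The fallback sets out from 11 and comes back at 14. Treatment of 11 with butyllithium (2.2 equiv, THF, −78 to 0 °C; Fritsch–Buttenberg–Wiechell-type elimination) and trapping of the acetylide with MeI gives (2R)-6-methoxy-2,8-dimethyl-2-(pent-3-yn-1-yl)chromane F1. Hydrozirconation with excess Cp2Zr(H)Cl (THF, 40 °C, equilibration puts zirconium on the methyl-bearing carbon) and iodinolysis give (2R)-2-[(3E)-4-iodopent-3-en-1-yl]-6-methoxy-2,8-dimethylchromane F2. Negishi coupling of F2 with the same zinc homoenolate 12 (Pd(PPh3)4, THF, 40 °C, retention) gives 14 with the methyl group already in place. This also removes the need for the methylation half of step 8; only its acid hydrolysis remains.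

**Step 4 (C–O ring closure).** The aryl bromide is electron-rich and flanked by two ortho substituents, so oxidative addition and C–O reductive elimination may be slow. The fallback sets out from 7 and comes back at 8, and changes from a palladium-mediated closure on the bromide to a copper-mediated Ullmann closure on the iodide. Aromatic Finkelstein exchange (CuI 10 mol%, NaI, trans-N,N'-dimethylcyclohexane-1,2-diamine, dioxane, 110 °C) gives (3R)-1-(2-iodo-5-methoxy-3-methylphenyl)-3,7-dimethyloct-6-en-3-ol F3. Ullmann-type etherification (CuI, 3,4,7,8-tetramethyl-1,10-phenanthroline, Cs2CO3, toluene, 110 °C) then closes it to 8, again without touching the stereocentre.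

**Step 3 (hydroboration and Suzuki coupling).** The free tertiary alcohol consumes borane and may slow transmetalation, and the coupling must discriminate iodide from bromide. The fallback sets out from 4 and 5 and comes back at 7. Heck arylation of the vinyl group of 5 with 4 at the C–I bond (Pd(OAc)2, Bu4NCl, NaHCO3, DMF, 60 °C) gives (1E,3R)-1-(2-bromo-5-methoxy-3-methylphenyl)-3,7-dimethylocta-1,6-dien-3-ol F4. Chemoselective saturation of the 1,2-disubstituted styrenyl alkene with diimide (2-nitrobenzenesulfonylhydrazide, Et3N, CH2Cl2, rt), which spares the trisubstituted alkene and the aryl bromide, then gives 7.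

## Further compounds

F1 | step 7 | (2R)-6-methoxy-2,8-dimethyl-2-(pent-3-yn-1-yl)chromane | COc1cc(C)c2c(c1)CC[C@@](C)(CCC#CC)O2
F2 | step 7 | (2R)-2-[(3E)-4-iodopent-3-en-1-yl]-6-methoxy-2,8-dimethylchromane | COc1cc(C)c2c(c1)CC[C@@](C)(CC/C=C(\C)I)O2
F3 | step 4 | (3R)-1-(2-iodo-5-methoxy-3-methylphenyl)-3,7-dimethyloct-6-en-3-ol | COc1cc(C)c(I)c(c1)CC[C@@](C)(CCC=C(C)C)O
F4 | step 3 | (1E,3R)-1-(2-bromo-5-methoxy-3-methylphenyl)-3,7-dimethylocta-1,6-dien-3-ol | COc1cc(C)c(Br)c(c1)/C=C/[C@@](C)(CCC=C(C)C)O
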